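**Retrosynthetic overview**

1. The diacid comes from one basic hydrolysis of a C19 N‑acyloxazolidinone / C18 methyl ester.
2. Key disconnection: C3=C4 (Horner–Wadsworth–Emmons) and O–C3 (oxa‑Michael) are opened together, so the 14‑membered carbocycle and the oxolane close in the same operation, setting C3 and C4.
3. C4–C5 (phosphonoacetate alkylation) and C8–C9 (Evans alkylation, sets C8) lead back to a 5‑bromopentanoyl oxazolidinone and a homoallylic triflate.
4. C12–C13 (nickel‑catalysed Grignard opening of 5‑methyl‑2,3‑dihydrofuran) fixes the Z alkene and leads back to a bromoethyl lactol acetal.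
5. C1–C2 (allyl opening of a Shi epoxide, sets C1) leads back to 5‑bromo‑2‑methylpent‑2‑ene; the early lactol ring is only a masked C3 aldehyde, and both target rings form last.

Assumption: atoms carry cembrane‑type labels (C1 = ring CH bearing the CMe2–O carbon C15; C2 = oxolane CH2; C3 = O–CH; C4 and C8 = the CH–CO2H carbons with carboxyl carbons C18 and C19; C11=C12 = ring alkene with methyl C20); in these labels the SMILES reads (1R,3R,4S,8R,11Z).

**Route**

Step 1
Reactants: 1 5-bromo-2-methylpent-2-ene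
Product: 2 (3R)-3-(2-bromoethyl)-2,2-dimethyloxirane
Conditions: 1,2:4,5-di-O-isopropylidene-β-D-erythro-2,3-hexodiulo-2,6-pyranose (C12H18O6, 0.3 equiv), KHSO5, K2CO3, Bu4NHSO4 (cat.), MeCN/CH2(OMe)2/aq. Na2B4O7 buffer, 0 °C
Reagents that add atoms: potassium peroxymonosulfate, [K+].[O-]S(=O)(=O)OO
Why: Shi asymmetric epoxidation; the chiral dioxirane from the fructose-derived ketone delivers oxygen to one face of the trisubstituted alkene (spiro transition state) and gives the R epoxide, which becomes C1 after inversion in step 2.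

Step 2
Reactants: 2 (3R)-3-(2-bromoethyl)-2,2-dimethyloxirane; 3 allylmagnesium bromide
Product: 4 (3S)-3-(2-bromoethyl)-2-methylhex-5-en-2-ol
Conditions: CuI (10 mol %), THF/Et2O, −40 to −20 °C
Reagents that add atoms: none
Why: Copper-catalysed SN2 opening of the epoxide by the allyl Grignard reagent at the less substituted carbon with inversion sets C1 and frees the tertiary alcohol that later becomes the ring oxygen; the low temperature spares the primary bromide.

Step 3
Reactants: 4 (3S)-3-(2-bromoethyl)-2-methylhex-5-en-2-ol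
Product: 6 (4S)-4-(2-bromoethyl)-2-methoxy-5,5-dimethyloxolane, via bromo lactol 5 (not isolated)
Conditions: O3, CH2Cl2/MeOH, −78 °C; Me2S; then 4-MeC6H4SO3H (cat.), MeOH, rt
Reagents that add atoms: methanol, CO
Why: Ozonolysis of the only alkene gives the C3 aldehyde, which closes onto the tertiary alcohol as lactol 5, and Fischer acetalisation masks it as the methyl acetal (anomer mixture) so that a Grignard reagent can be made; C1 is untouched.

Step 4
Reactants: 6 (4S)-4-(2-bromoethyl)-2-methoxy-5,5-dimethyloxolane; 7 5-methyl-2,3-dihydrofuran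
Product: 9 (3Z)-6-[(3R)-5-methoxy-2,2-dimethyloxolan-3-yl]-4-methylhex-3-en-1-ol, via Grignard reagent 8 (not isolated)
Conditions: Mg, THF, 40 °C; then 7, NiCl2(PPh3)2 (5 mol %), toluene, 90 °C
Reagents that add atoms: none
Why: Wenkert coupling; nickel inserts into the vinylic C–O bond of the cyclic enol ether and the alkyl group replaces oxygen with retention, so C13 stays cis to the CH2CH2O arm and the Z trisubstituted alkene is fixed by the ring geometry of 7.

Step 5
Reactants: 9 (3Z)-6-[(3R)-5-methoxy-2,2-dimethyloxolan-3-yl]-4-methylhex-3-en-1-ol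
Product: 10 (3Z)-6-[(3R)-5-methoxy-2,2-dimethyloxolan-3-yl]-4-methylhex-3-en-1-yl trifluoromethanesulfonate
Conditions: Tf2O, 2,6-lutidine, CH2Cl2, −78 °C, used at once
Reagents that add atoms: trifluoromethanesulfonic anhydride, O=S(=O)(OS(=O)(=O)C(F)(F)F)C(F)(F)F
Why: Sulfonylation of the primary alcohol gives a triflate reactive enough for an imide enolate at −78 °C; no stereocentre is involved.

Step 6
Reactants: 11 (4S)-4-benzyl-1,3-oxazolidin-2-one; 12 5-bromopentanoyl chloride
Product: 13 (4S)-4-benzyl-3-(5-bromopentanoyl)-1,3-oxazolidin-2-one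
Conditions: n-BuLi, THF, −78 °C; then 12, −78 to 0 °C
Reagents that add atoms: none
Why: N-acylation of the lithiated oxazolidinone installs the auxiliary on the C19 carbonyl of the C5–C8 unit.

Step 7
Reactants: 13 (4S)-4-benzyl-3-(5-bromopentanoyl)-1,3-oxazolidin-2-one; 10 (3Z)-6-[(3R)-5-methoxy-2,2-dimethyloxolan-3-yl]-4-methylhex-3-en-1-yl trifluoromethanesulfonate
Product: 14 (4S)-4-benzyl-3-{(2S,5Z)-2-(3-bromopropyl)-8-[(3R)-5-methoxy-2,2-dimethyloxolan-3-yl]-6-methyloct-5-enoyl}-1,3-oxazolidin-2-one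
Conditions: NaN(SiMe3)2, THF, −78 °C; then 10, −78 to −40 °C
Reagents that add atoms: none
Why: Evans asymmetric alkylation; the chelated Z sodium enolate is alkylated by the primary triflate on the face opposite the benzyl group, which sets C8 (the intramolecular four-ring closure onto the bromide is too slow to compete).

Step 8
Reactants: 14 (4S)-4-benzyl-3-{(2S,5Z)-2-(3-bromopropyl)-8-[(3R)-5-methoxy-2,2-dimethyloxolan-3-yl]-6-methyloct-5-enoyl}-1,3-oxazolidin-2-one; 15 trimethyl phosphonoacetate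
Product: 17 methyl (6R,9Z)-6-{[(4S)-4-benzyl-2-oxo-1,3-oxazolidin-3-yl]carbonyl}-2-(dimethoxyphosphoryl)-12-[(3R)-5-hydroxy-2,2-dimethyloxolan-3-yl]-10-methyldodec-9-enoate, via acetal phosphonate 16 (not isolated)
Conditions: NaH (slightly less than 15), NaI (cat.), DMF, 50 °C; then 1 M HCl, THF, rt
Reagents that add atoms: water, O
Why: SN2 alkylation of the stabilised phosphonoacetate anion by the primary bromide makes the C4–C5 bond (C4 epimers, irrelevant), and aqueous acid hydrolyses the methyl acetal to the lactol, the masked C3 aldehyde; the weakly basic anion does not epimerise C8.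

Step 9
Reactants: 17 methyl (6R,9Z)-6-{[(4S)-4-benzyl-2-oxo-1,3-oxazolidin-3-yl]carbonyl}-2-(dimethoxyphosphoryl)-12-[(3R)-5-hydroxy-2,2-dimethyloxolan-3-yl]-10-methyldodec-9-enoate
Product: 19 methyl (1R,4Z,8R,12S,13R)-8-{[(4S)-4-benzyl-2-oxo-1,3-oxazolidin-3-yl]carbonyl}-4,15,15-trimethyl-14-oxabicyclo[11.2.1]hexadec-4-ene-12-carboxylate, via macrocyclic hydroxy enoate 18 (not isolated)
Conditions: LiCl, DBU, MeCN (2 mM, slow addition), 25 to 60 °C
Reagents that add atoms: none
Why: Masamune–Roush intramolecular Horner–Wadsworth–Emmons olefination of the open hydroxy-aldehyde form of the lactol closes the 14-membered carbocycle as (E)-enoate 18, and the tertiary alkoxide freed by that ring opening then adds 5-exo to C3 (oxa-Michael) to close the oxolane; the oxolane can bridge C1 and C3 of the macrocycle only cis and the addition is reversible, which fixes C3 as R, and the ester enolate is protonated anti to the new C3–O bond with H3 in the enolate plane (allylic 1,3-strain, the anti-addition preference of alkoxide additions to α-substituted enoates), which gives 4S.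

Step 10
Reactants: 19 methyl (1R,4Z,8R,12S,13R)-8-{[(4S)-4-benzyl-2-oxo-1,3-oxazolidin-3-yl]carbonyl}-4,15,15-trimethyl-14-oxabicyclo[11.2.1]hexadec-4-ene-12-carboxylate
Product: 20 (1R,4Z,8R,12S,13R)-4,15,15-trimethyl-14-oxabicyclo[11.2.1]hexadec-4-ene-8,12-dicarboxylic acid (the target)
Conditions: LiOH, H2O2, THF/H2O, 0 °C to rt; Na2SO3; then 1 M HCl
Reagents that add atoms: lithium hydroxide, [Li+].[OH-]; hydrogen peroxide, OO
Why: Lithium hydroperoxide cleaves the exocyclic imide carbonyl (Evans auxiliary removal) and hydroxide saponifies the methyl ester, so both acids are freed in one hydrolysis without touching the four stereocentres or the Z alkene.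

**Compound list**

1 | 5-bromo-2-methylpent-2-ene | CC(C)=CCCBr | starting material
2 | (3R)-3-(2-bromoethyl)-2,2-dimethyloxirane | BrCC[C@H]1OC1(C)C | intermediate
3 | allylmagnesium bromide | C=CC[Mg]Br | starting material
4 | (3S)-3-(2-bromoethyl)-2-methylhex-5-en-2-ol | C=CC[C@@H](CCBr)C(C)(C)O | intermediate
5 | (4S)-4-(2-bromoethyl)-5,5-dimethyloxolan-2-ol, both anomers (not isolated) | OC1C[C@@H](CCBr)C(C)(C)O1 | intermediate
6 | (4S)-4-(2-bromoethyl)-2-methoxy-5,5-dimethyloxolane, both anomers | COC1C[C@@H](CCBr)C(C)(C)O1 | intermediate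
7 | 5-methyl-2,3-dihydrofuran | CC1=CCCO1 | starting material
8 | bromo{2-[(3S)-5-methoxy-2,2-dimethyloxolan-3-yl]ethyl}magnesium (not isolated) | COC1C[C@@H](CC[Mg]Br)C(C)(C)O1 | intermediate
9 | (3Z)-6-[(3R)-5-methoxy-2,2-dimethyloxolan-3-yl]-4-methylhex-3-en-1-ol | OCC/C=C(/C)CC[C@@H]1CC(OC)OC1(C)C | intermediate
10 | (3Z)-6-[(3R)-5-methoxy-2,2-dimethyloxolan-3-yl]-4-methylhex-3-en-1-yl trifluoromethanesulfonate | O=S(=O)(OCC/C=C(/C)CC[C@@H]1CC(OC)OC1(C)C)C(F)(F)F | intermediate
11 | (4S)-4-benzyl-1,3-oxazolidin-2-one | O=C1OC[C@H](Cc2ccccc2)N1 | starting material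
12 | 5-bromopentanoyl chloride | O=C(Cl)CCCCBr | starting material
13 | (4S)-4-benzyl-3-(5-bromopentanoyl)-1,3-oxazolidin-2-one | O=C(CCCCBr)N1[C@@H](Cc2ccccc2)COC1=O | intermediate
14 | (4S)-4-benzyl-3-{(2S,5Z)-2-(3-bromopropyl)-8-[(3R)-5-methoxy-2,2-dimethyloxolan-3-yl]-6-methyloct-5-enoyl}-1,3-oxazolidin-2-one | O=C([C@H](CCCBr)CC/C=C(/C)CC[C@@H]1CC(OC)OC1(C)C)N1[C@@H](Cc2ccccc2)COC1=O | intermediate
15 | trimethyl phosphonoacetate | COC(=O)CP(=O)(OC)OC | starting material
16 | methyl (6R,9Z)-6-{[(4S)-4-benzyl-2-oxo-1,3-oxazolidin-3-yl]carbonyl}-2-(dimethoxyphosphoryl)-12-[(3R)-5-methoxy-2,2-dimethyloxolan-3-yl]-10-methyldodec-9-enoate (not isolated) | O=C([C@H](CCCC(C(=O)OC)P(=O)(OC)OC)CC/C=C(/C)CC[C@@H]1CC(OC)OC1(C)C)N1[C@@H](Cc2ccccc2)COC1=O | intermediate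
17 | methyl (6R,9Z)-6-{[(4S)-4-benzyl-2-oxo-1,3-oxazolidin-3-yl]carbonyl}-2-(dimethoxyphosphoryl)-12-[(3R)-5-hydroxy-2,2-dimethyloxolan-3-yl]-10-methyldodec-9-enoate | O=C([C@H](CCCC(C(=O)OC)P(=O)(OC)OC)CC/C=C(/C)CC[C@@H]1CC(O)OC1(C)C)N1[C@@H](Cc2ccccc2)COC1=O | intermediate
18 | methyl (1E,4R,7Z,11R)-11-{[(4S)-4-benzyl-2-oxo-1,3-oxazolidin-3-yl]carbonyl}-4-(2-hydroxypropan-2-yl)-7-methylcyclotetradeca-1,7-diene-1-carboxylate (not isolated) | CC(C)(O)[C@H]1C/C=C(/C(=O)OC)CCC[C@@H](C(=O)N2[C@@H](Cc3ccccc3)COC2=O)CC/C=C(/C)CC1 | intermediate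
19 | methyl (1R,4Z,8R,12S,13R)-8-{[(4S)-4-benzyl-2-oxo-1,3-oxazolidin-3-yl]carbonyl}-4,15,15-trimethyl-14-oxabicyclo[11.2.1]hexadec-4-ene-12-carboxylate | C/C1=C/CC[C@H](C(=O)N3[C@@H](Cc4ccccc4)COC3=O)CCC[C@H](C(=O)OC)[C@H]2C[C@@H](CC1)C(C)(C)O2 | intermediate
20 | (1R,4Z,8R,12S,13R)-4,15,15-trimethyl-14-oxabicyclo[11.2.1]hexadec-4-ene-8,12-dicarboxylic acid | C/C1=C/CC[C@H](C(=O)O)CCC[C@H](C(=O)O)[C@H]2C[C@@H](CC1)C(C)(C)O2 | target

**Step count and risks**

Total steps: 10. Longest linear sequence: 9 steps (steps 1–5 and 7–10; step 6 is a one-step side branch).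

The three steps most likely to fail:

Step 9. The intramolecular olefination competes with oligomerisation, an α-alkylated phosphonate reacts slowly with a lactol, and the C4 protonation (or later base-induced epimerisation or retro-addition) may erode the 3R,4S arrangement. The fallback sets out from triflate 10 and returns to the route at 19. Triflate 10 alkylates the sodium enolate of (4S)-4-benzyl-3-(hept-6-enoyl)-1,3-oxazolidin-2-one F1 (from 11 and hept-6-enoyl chloride) to give (4S)-4-benzyl-3-{(2R,5Z)-8-[(3R)-5-methoxy-2,2-dimethyloxolan-3-yl]-6-methyl-2-(pent-4-en-1-yl)oct-5-enoyl}-1,3-oxazolidin-2-one F2. Aqueous acid frees the lactol (4S)-4-benzyl-3-{(2R,5Z)-8-[(3R)-5-hydroxy-2,2-dimethyloxolan-3-yl]-6-methyl-2-(pent-4-en-1-yl)oct-5-enoyl}-1,3-oxazolidin-2-one F3. Methylenation with Ph3P=CH2 gives the diene tertiary alcohol (4S)-4-benzyl-3-[(2R,5Z,9R)-9-(2-hydroxypropan-2-yl)-6-methyl-2-(pent-4-en-1-yl)dodeca-5,11-dienoyl]-1,3-oxazolidin-2-one F4. Ring-closing metathesis with the second-generation Grubbs catalyst RuCl2(=CHPh)(PCy3)(H2IMes) gives the 14-membered cycloalkene (4S)-4-benzyl-3-{[(1R,4Z,8R,10E)-8-(2-hydroxypropan-2-yl)-5-methylcyclotetradeca-4,10-dien-1-yl]carbonyl}-1,3-oxazolidin-2-one F5. Intramolecular alkoxycarbonylation (PdCl2, CuCl2, CO, MeOH) then closes the oxolane and installs the C18 methyl ester by stereospecific anti addition across the E alkene, which gives 19 with C3 and C4 set by the alkene geometry instead of by protonation.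

Step 4. A primary alkyl Grignard reagent with β-hydrogens can give reduction or homocoupling on nickel instead of the ring-opening coupling. The fallback sets out from 6 and returns at 9. Halide exchange (NaI, acetone) gives (4S)-4-(2-iodoethyl)-2-methoxy-5,5-dimethyloxolane F6. Separately, 2,3-dihydrofuran is lithiated at C5 (t-BuLi) and added to MeLi/CuBr·SMe2. Warming brings about the 1,2-metalate rearrangement (methyl migrates from copper to the vinylic carbon with inversion and the ring opens) to give lithium (3Z)-4-cupriopent-3-en-1-olate F7. Alkylation of F7 by F6 in THF/DMPU gives 9 with the same Z geometry.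

Step 10. The hindered β-alkoxy methyl ester may need forcing hydroxide conditions, which risk retro-oxa-Michael opening or epimerisation at C4. The fallback sets out from 19 and returns at 20. LiBH4 reduces both acyl groups to give the diol [(1R,4Z,8R,12R,13R)-4,15,15-trimethyl-14-oxabicyclo[11.2.1]hexadec-4-ene-8,12-diyl]dimethanol F8. Oxidation with 2,2,6,6-tetramethylpiperidin-1-oxyl (C9H18NO, cat.), NaClO2 and NaOCl (cat.) in MeCN/phosphate buffer converts both primary alcohols into the carboxylic acids of 20.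

**Further compounds**

F1 | step 9 | (4S)-4-benzyl-3-(hept-6-enoyl)-1,3-oxazolidin-2-one | C=CCCCCC(=O)N1[C@@H](Cc2ccccc2)COC1=O
F2 | step 9 | (4S)-4-benzyl-3-{(2R,5Z)-8-[(3R)-5-methoxy-2,2-dimethyloxolan-3-yl]-6-methyl-2-(pent-4-en-1-yl)oct-5-enoyl}-1,3-oxazolidin-2-one | O=C([C@H](CCCC=C)CC/C=C(/C)CC[C@@H]1CC(OC)OC1(C)C)N1[C@@H](Cc2ccccc2)COC1=O
F3 | step 9 | (4S)-4-benzyl-3-{(2R,5Z)-8-[(3R)-5-hydroxy-2,2-dimethyloxolan-3-yl]-6-methyl-2-(pent-4-en-1-yl)oct-5-enoyl}-1,3-oxazolidin-2-one | O=C([C@H](CCCC=C)CC/C=C(/C)CC[C@@H]1CC(O)OC1(C)C)N1[C@@H](Cc2ccccc2)COC1=O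
F4 | step 9 | (4S)-4-benzyl-3-[(2R,5Z,9R)-9-(2-hydroxypropan-2-yl)-6-methyl-2-(pent-4-en-1-yl)dodeca-5,11-dienoyl]-1,3-oxazolidin-2-one | O=C([C@H](CCCC=C)CC/C=C(/C)CC[C@H](CC=C)C(C)(C)O)N1[C@@H](Cc2ccccc2)COC1=O
F5 | step 9 | (4S)-4-benzyl-3-{[(1R,4Z,8R,10E)-8-(2-hydroxypropan-2-yl)-5-methylcyclotetradeca-4,10-dien-1-yl]carbonyl}-1,3-oxazolidin-2-one | CC(C)(O)[C@H]1C/C=C/CCC[C@@H](C(=O)N2[C@@H](Cc3ccccc3)COC2=O)CC/C=C(/C)CC1
F6 | step 4 | (4S)-4-(2-iodoethyl)-2-methoxy-5,5-dimethyloxolane | COC1C[C@@H](CCI)C(C)(C)O1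
F7 | step 4 | lithium (3Z)-4-cupriopent-3-en-1-olate | [Li]OCC/C=C(/C)[Cu]
F8 | step 10 | [(1R,4Z,8R,12R,13R)-4,15,15-trimethyl-14-oxabicyclo[11.2.1]hexadec-4-ene-8,12-diyl]dimethanol | C/C1=C/CC[C@H](CO)CCC[C@H](CO)[C@H]2C[C@@H](CC1)C(C)(C)O2
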